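## Retrosynthetic overview

- **Feature:** in the side chain, C5'–C10' is an unbranched six-carbon run with syn oxygens on C6' and C8' and a bare methylene at C7'. C10' is an aldehyde carbon once the C9'=C10' styrene is read as a dehydrated phenyl carbinol. With Cl on C5' this is a 6-chloro-2,4,6-trideoxyhexopyranose, an oxane ring made of O(C6'), C6', C7', C8', C9' and C10'.
- **Key cut:** C6'–C7' and C8'–C9' come from an aldolase-catalysed double aldol of chloroacetaldehyde with two acetaldehydes, and the lactol bond C10'–O(C6') closes in the same operation.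
- **Right end and centre:** phenyl goes onto C10' by Grignard addition and dehydration. C4' is a dithiane carbon that links oxirane carbon C5' to propargylic C3' and is then reduced 1,3-anti under direction of the C6' hydroxyl.
- **Left end:** C6 is a formyl carbon put on the C1' acetylide and set by allylboration. Acrylate ring-closing metathesis builds the pyranone, semihydrogenation gives the Z C1'=C2' alkene, and desilylation ends the route.
- **Ring order:** oxane (step 1, opened in step 4), oxirane C5'–C6' (step 4, opened in step 8), 5,6-dihydropyran-2-one (step 16). The dithiane ring is bought and removed in step 9.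

Key step: step 1

Assumption: the lactone is numbered O1, C2–C6 and the side chain C1'–C10' (phenyl on C10'), so the given SMILES reads (6R,1'Z,4'S,6'R,8'R,9'E). C4'/C6' are anti and C6'/C8' are syn. TBS = tert-butyldimethylsilyl.

## Route

Step 1
Reactants: 1 chloroacetaldehyde; 2 acetaldehyde (two equivalents)
Product: 5 (4R,6S)-6-(chloromethyl)oxane-2,4-diol (anomer mixture), via (S)-4-chloro-3-hydroxybutanal 3 (not isolated), via (3R,5S)-6-chloro-3,5-dihydroxyhexanal 4 (not isolated)
Conditions: 2-deoxy-D-ribose-5-phosphate aldolase (E. coli enzyme), aq NaHCO3 buffer pH 7.3, 25 °C, slow co-feed of 1 and 2 (1 : 2.1)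
Reagents that add atoms: none
Why: The active-site lysine of the aldolase turns acetaldehyde 2 into an enamine that adds to the carbonyl of 1 (bond C6'–C7'); hydrolysis releases aldol 3, which is taken up again as acceptor for a second enzyme-bound enamine of 2 (bond C8'–C9') to give 4. This is the known sequential cross-aldol activity of this enzyme towards α-haloacetaldehydes, so no new reactivity is asked of it. The oxane ring closes spontaneously by 6-exo-trig addition of the C6' hydroxyl to the C10' aldehyde of 4, giving lactol 5 as an anomer mixture that is harmless because C10' ends up sp2. C6' and C8' are each set by the chiral active site, which exposes the same spatial face of both acceptor carbonyls to the enamine, hence the syn relation and the absolute sense (S at the chloromethyl carbinol, which becomes 6'R in the target by a priority change only, and 8'R). The step needs a clean donor/acceptor assignment and a stop after two additions: 1 is not accepted as donor and is the more electrophilic acceptor, and lactol formation withdraws the free aldehyde of 4 from a third aldol. Slow co-feeding keeps both aldehydes dilute so that the protein is not alkylated or cross-linked.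

Step 2
Reactants: 5 (4R,6S)-6-(chloromethyl)oxane-2,4-diol
Product: 6 (4R,6S)-6-(chloromethyl)-4-hydroxyoxan-2-one
Conditions: Br2, BaCO3, H2O, 0 °C to rt
Reagents that add atoms: none
Why: Bromine-water oxidation of a hemiacetal (the classical aldose to aldonolactone oxidation) is much faster than oxidation of the isolated C8' carbinol, BaCO3 takes up the HBr, and no stereocentre is involved.

Step 3
Reactants: 6 (4R,6S)-6-(chloromethyl)-4-hydroxyoxan-2-one
Product: 7 (4R,6S)-4-(TBSO)-6-(chloromethyl)oxan-2-one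
Conditions: TBSCl, imidazole, DMF, rt
Reagents that add atoms: tert-butyldimethylsilyl chloride, CC(C)(C)[Si](C)(C)Cl
Why: Imidazole-promoted silylation of the only hydroxyl (C8'–OH) is a standard protection, and the weak base does not provoke β-elimination of the β-oxygenated lactone.

Step 4
Reactants: 7 (4R,6S)-4-(TBSO)-6-(chloromethyl)oxan-2-one
Product: 9 methyl (3R)-3-(TBSO)-4-[(2S)-oxiran-2-yl]butanoate, via chlorohydrin methyl ester 8 (not isolated)
Conditions: K2CO3 (1.2 equiv), MeOH, 0 °C to rt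
Reagents that add atoms: methanol, CO
Why: Carbonate-promoted methanolysis (transesterification) opens the δ-lactone to chlorohydrin 8, whose C6' alkoxide displaces the neighbouring chloride in a 3-exo-tet Williamson closure that breaks only the C5'–Cl bond, so C6' keeps its configuration and the oxirane is in place before any benzylic hydroxyl exists in the molecule.

Step 5
Reactants: 9 methyl (3R)-3-(TBSO)-4-[(2S)-oxiran-2-yl]butanoate
Product: 10 (3R)-3-(TBSO)-4-[(2S)-oxiran-2-yl]butanal
Conditions: i-Bu2AlH (1.05 equiv), CH2Cl2, −78 °C; then aq potassium sodium tartrate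
Reagents that add atoms: none
Why: Partial ester reduction with i-Bu2AlH stops at the tetrahedral aluminium hemiacetal at −78 °C and releases the aldehyde only on work-up, while oxirane and silyl ether are inert at this temperature.

Step 6
Reactants: 10 (3R)-3-(TBSO)-4-[(2S)-oxiran-2-yl]butanal; 11 phenylmagnesium bromide
Product: 12 (3S)-3-(TBSO)-4-[(2S)-oxiran-2-yl]-1-phenylbutan-1-ol (C10' epimers)
Conditions: PhMgBr (1.2 equiv), THF, −78 °C; aq NH4Cl at −78 °C
Reagents that add atoms: none
Why: Grignard 1,2-addition to the aldehyde is much faster than uncatalysed opening of a terminal oxirane at −78 °C, the cold quench keeps the benzylic alkoxide from attacking the oxirane, and the C10' epimer mixture is harmless because this centre is erased in step 7.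

Step 7
Reactants: 12 (3S)-3-(TBSO)-4-[(2S)-oxiran-2-yl]-1-phenylbutan-1-ol
Product: 13 tert-butyl(dimethyl){[(1E,3R)-4-[(2S)-oxiran-2-yl]-1-phenylbut-1-en-3-yl]oxy}silane
Conditions: Ph2S[OC(CF3)2Ph]2 (Martin sulfurane), CH2Cl2, 0 °C to rt
Reagents that add atoms: none
Why: Martin sulfurane dehydration turns the benzylic hydroxyl into an alkoxysulfonium leaving group that departs with loss of one of the C9' hydrogens (the only β-hydrogens), the transition state with phenyl and the C8' chain anti leads to the conjugated E alkene, and the non-acidic medium spares oxirane and silyl ether.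

Step 8
Reactants: 13 styrenyl oxirane; 14 2-(trimethylsilyl)-1,3-dithiane; 15 3-bromo-1-(trimethylsilyl)prop-1-yne
Product: 20 (2S,4R,5E)-4-(TBSO)-6-phenyl-1-{2-[3-(trimethylsilyl)prop-2-yn-1-yl]-1,3-dithian-2-yl}hex-5-en-2-ol, via 2-lithio-2-(trimethylsilyl)-1,3-dithiane 16 (not isolated), via C-silyl lithium alkoxide 17 (not isolated), via relayed 2-lithiodithiane 18 (not isolated), via O-trimethylsilyl ether 19 (not isolated)
Conditions: 14, t-BuLi, Et2O, −78 to −45 °C; add 13, −78 to −25 °C; add 15 in HMPA–Et2O, −78 to 0 °C; then citric acid, MeOH, rt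
Reagents that add atoms: none
Why: Three-component dithiane linchpin coupling (anion relay through a 1,4-Brook rearrangement): 16 opens the oxirane at the unhindered C5' to alkoxide 17, HMPA then lets Me3Si migrate from C4' to the C6' oxygen, the relayed carbanion 18 is alkylated in SN2 fashion by propargylic bromide 15, no alkyllithium ever meets the styrene or a propargylic CH2 next to a dithiane, C6' is untouched because its C–O bond stays intact, and acid methanolysis strips only the labile O–SiMe3 group of 19 so that the C6' hydroxyl is free for step 10.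

Step 9
Reactants: 20 hydroxy dithiane
Product: 21 (6S,8R,9E)-8-(TBSO)-6-hydroxy-10-phenyl-1-(trimethylsilyl)dec-9-en-1-yn-4-one
Conditions: MeI, CaCO3, MeCN–H2O (9:1), 40 °C
Reagents that add atoms: water, O
Why: Alkylative thioacetal hydrolysis (S-methylation, ring opening, attack of water) runs close to neutrality over solid CaCO3, which should keep the β,γ-alkynyl ketone from shifting to the allenyl ketone and the β-hydroxy ketone from eliminating, and MeI leaves styrene, alkyne and silyl groups alone.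

Step 10
Reactants: 21 β-hydroxy ketone
Product: 22 (4S,6R,8R,9E)-8-(TBSO)-10-phenyl-1-(trimethylsilyl)dec-9-en-1-yne-4,6-diol
Conditions: Me4NBH(OAc)3, MeCN–AcOH (1:1), −30 °C; then aq potassium sodium tartrate
Reagents that add atoms: none
Why: Evans–Saksena reduction: the C6' hydroxyl displaces acetate from boron and hydride is delivered intramolecularly through a chair-like six-membered transition state to the ketone face that gives the 1,3-anti diol, which here is 4'S.

Step 11
Reactants: 22 anti diol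
Product: 23 (4S,6R,8R,9E)-4,6,8-tris(TBSO)-10-phenyl-1-(trimethylsilyl)dec-9-en-1-yne
Conditions: TBSOTf, 2,6-lutidine, CH2Cl2, 0 °C
Reagents that add atoms: tert-butyldimethylsilyl trifluoromethanesulfonate, CC(C)(C)[Si](C)(C)OS(=O)(=O)C(F)(F)F
Why: A silyl triflate with a hindered pyridine base silylates both secondary hydroxyls quickly at 0 °C without touching the C-silyl alkyne or the cinnamyl ether.

Step 12
Reactants: 23 C-silyl alkyne
Product: 24 (4S,6R,8R,9E)-4,6,8-tris(TBSO)-10-phenyldec-9-en-1-yne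
Conditions: K2CO3 (cat.), MeOH–THF, rt
Reagents that add atoms: none
Why: Methoxide-catalysed protiodesilylation cleaves the C(sp)–SiMe3 bond selectively, since the three hindered O–TBS groups are stable to K2CO3 in methanol.

Step 13
Reactants: 24 terminal alkyne; 25 N,N-dimethylformamide
Product: 27 (5S,7R,9R,10E)-5,7,9-tris(TBSO)-11-phenylundec-10-en-2-ynal, via lithium acetylide 26 (not isolated)
Conditions: n-BuLi (1.0 equiv), THF, −78 °C; DMF, −78 to 0 °C; inverse quench into aq KH2PO4
Reagents that add atoms: none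
Why: Acid–base lithiation of the terminal alkyne is instantaneous at −78 °C so that one equivalent of n-BuLi cannot add to the styrene, acetylide 26 is formylated by 25, and the buffered inverse quench collapses the hemiaminal alkoxide to the ynal without conjugate addition of dimethylamine.

Step 14
Reactants: 27 ynal; 28 B-allylbis(isopinocampheyl)borane derived from (−)-α-pinene
Product: 30 (4R,8S,10R,12R,13E)-8,10,12-tris(TBSO)-14-phenyltetradeca-1,13-dien-5-yn-4-ol, via homoallyl diisopinocampheylborinate 29 (not isolated)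
Conditions: 28, Et2O, −78 °C; then NaOH, H2O2, 0 °C to rt
Reagents that add atoms: none
Why: Brown allylboration through a closed chair (Zimmerman–Traxler) transition state, in which the isopinocampheyl groups derived from (−)-α-pinene steer allyl onto the Re face of the aldehyde and so set 6R under reagent control, the nearest resident centre C4' being four carbons away, after which alkaline peroxide cleaves borinate 29.

Step 15
Reactants: 30 homoallylic propargylic alcohol; 31 acryloyl chloride
Product: 32 (4R,8S,10R,12R,13E)-8,10,12-tris(TBSO)-14-phenyltetradeca-1,13-dien-5-yn-4-yl prop-2-enoate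
Conditions: acryloyl chloride, i-Pr2NEt, DMAP (cat.), CH2Cl2, 0 °C
Reagents that add atoms: none
Why: DMAP-catalysed O-acylation of the propargylic alcohol takes place at oxygen only, so C6 is retained.

Step 16
Reactants: 32 acrylate
Product: 33 (6R)-6-[(4S,6R,8R,9E)-4,6,8-tris(TBSO)-10-phenyldec-9-en-1-yn-1-yl]-5,6-dihydro-2H-pyran-2-one
Conditions: first-generation Grubbs catalyst RuCl2(PCy3)2(=CHPh) (10 mol %), CH2Cl2 (2 mM), reflux
Reagents that add atoms: none
Why: Ring-closing metathesis: the ruthenium carbene loads on the monosubstituted allyl alkene and closes onto the acrylate to the six-membered unsaturated lactone with loss of ethylene, a closure known for acrylates of 1-alkynyl homoallylic alcohols because the first-generation catalyst is sluggish towards internal alkynes and 1,2-disubstituted styrenes.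

Step 17
Reactants: 33 alkynyl lactone
Product: 34 (6R)-6-[(1Z,4S,6R,8R,9E)-4,6,8-tris(TBSO)-10-phenyldeca-1,9-dien-1-yl]-5,6-dihydro-2H-pyran-2-one
Conditions: H2 (1 atm), Pd/CaCO3 poisoned with Pb(OAc)2 (Lindlar catalyst), quinoline, EtOAc, rt, stopped at 1 equiv H2
Reagents that add atoms: none
Why: Lindlar semihydrogenation delivers both hydrogens to one face of the adsorbed alkyne and thus gives the Z C1'=C2' alkene, the alkyne binding to lead-poisoned palladium far more strongly than the enoate or styrene double bonds as long as uptake is stopped at one equivalent.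

Step 18
Reactants: 34 tris-silyl ether
Product: 35 (6R)-6-[(1Z,4S,6R,8R,9E)-4,6,8-trihydroxy-10-phenyldeca-1,9-dien-1-yl]-5,6-dihydro-2H-pyran-2-one (target)
Conditions: HF·pyridine, pyridine, THF, 0 °C to rt
Reagents that add atoms: none
Why: Fluoride-driven cleavage of the three Si–O bonds with pyridine-buffered HF is mild enough to avoid ionisation of the cinnamyl C8' alcohol and opening of or conjugate addition to the unsaturated lactone, and it touches no stereocentre.

## Compound list

1 | chloroacetaldehyde | O=CCCl | starting material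
2 | acetaldehyde | CC=O | starting material
3 | (S)-4-chloro-3-hydroxybutanal (in situ) | O=CC[C@H](O)CCl | intermediate
4 | (3R,5S)-6-chloro-3,5-dihydroxyhexanal (in situ) | O=CC[C@H](O)C[C@H](O)CCl | intermediate
5 | (4R,6S)-6-(chloromethyl)oxane-2,4-diol (anomer mixture) | OC1C[C@H](O)C[C@@H](CCl)O1 | intermediate
6 | (4R,6S)-6-(chloromethyl)-4-hydroxyoxan-2-one | O=C1C[C@H](O)C[C@@H](CCl)O1 | intermediate
7 | (4R,6S)-4-(TBSO)-6-(chloromethyl)oxan-2-one | O=C1C[C@H](O[Si](C)(C)C(C)(C)C)C[C@@H](CCl)O1 | intermediate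
8 | methyl (3R,5S)-3-(TBSO)-6-chloro-5-hydroxyhexanoate (in situ) | COC(=O)C[C@H](O[Si](C)(C)C(C)(C)C)C[C@H](O)CCl | intermediate
9 | methyl (3R)-3-(TBSO)-4-[(2S)-oxiran-2-yl]butanoate | COC(=O)C[C@H](O[Si](C)(C)C(C)(C)C)C[C@H]1CO1 | intermediate
10 | (3R)-3-(TBSO)-4-[(2S)-oxiran-2-yl]butanal | O=CC[C@H](O[Si](C)(C)C(C)(C)C)C[C@H]1CO1 | intermediate
11 | phenylmagnesium bromide | Br[Mg]c1ccccc1 | starting material
12 | (3S)-3-(TBSO)-4-[(2S)-oxiran-2-yl]-1-phenylbutan-1-ol (C10' epimers) | OC(C[C@H](O[Si](C)(C)C(C)(C)C)C[C@H]1CO1)c1ccccc1 | intermediate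
13 | tert-butyl(dimethyl){[(1E,3R)-4-[(2S)-oxiran-2-yl]-1-phenylbut-1-en-3-yl]oxy}silane | C1O[C@H]1C[C@@H](O[Si](C)(C)C(C)(C)C)/C=C/c1ccccc1 | intermediate
14 | 2-(trimethylsilyl)-1,3-dithiane | C[Si](C)(C)C1SCCCS1 | starting material
15 | 3-bromo-1-(trimethylsilyl)prop-1-yne | C[Si](C)(C)C#CCBr | starting material
16 | 2-lithio-2-(trimethylsilyl)-1,3-dithiane (in situ) | [Li]C1([Si](C)(C)C)SCCCS1 | intermediate
17 | lithium (2S,4R,5E)-4-(TBSO)-6-phenyl-1-[2-(trimethylsilyl)-1,3-dithian-2-yl]hex-5-en-2-olate (in situ) | C[Si](C)(C)C1(SCCCS1)C[C@@H](O[Li])C[C@@H](O[Si](C)(C)C(C)(C)C)/C=C/c1ccccc1 | intermediate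
18 | {2-[(2S,4R,5E)-4-(TBSO)-6-phenyl-2-(trimethylsilyloxy)hex-5-en-1-yl]-1,3-dithian-2-yl}lithium (in situ) | [Li]C1(SCCCS1)C[C@@H](O[Si](C)(C)C)C[C@@H](O[Si](C)(C)C(C)(C)C)/C=C/c1ccccc1 | intermediate
19 | O-trimethylsilyl ether of 20 (in situ) | C[Si](C)(C)C#CCC1(SCCCS1)C[C@@H](O[Si](C)(C)C)C[C@@H](O[Si](C)(C)C(C)(C)C)/C=C/c1ccccc1 | intermediate
20 | (2S,4R,5E)-4-(TBSO)-6-phenyl-1-{2-[3-(trimethylsilyl)prop-2-yn-1-yl]-1,3-dithian-2-yl}hex-5-en-2-ol | C[Si](C)(C)C#CCC1(SCCCS1)C[C@@H](O)C[C@@H](O[Si](C)(C)C(C)(C)C)/C=C/c1ccccc1 | intermediate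
21 | (6S,8R,9E)-8-(TBSO)-6-hydroxy-10-phenyl-1-(trimethylsilyl)dec-9-en-1-yn-4-one | C[Si](C)(C)C#CCC(=O)C[C@@H](O)C[C@@H](O[Si](C)(C)C(C)(C)C)/C=C/c1ccccc1 | intermediate
22 | (4S,6R,8R,9E)-8-(TBSO)-10-phenyl-1-(trimethylsilyl)dec-9-en-1-yne-4,6-diol | C[Si](C)(C)C#CC[C@H](O)C[C@@H](O)C[C@@H](O[Si](C)(C)C(C)(C)C)/C=C/c1ccccc1 | intermediate
23 | (4S,6R,8R,9E)-4,6,8-tris(TBSO)-10-phenyl-1-(trimethylsilyl)dec-9-en-1-yne | C[Si](C)(C)C#CC[C@H](O[Si](C)(C)C(C)(C)C)C[C@@H](O[Si](C)(C)C(C)(C)C)C[C@@H](O[Si](C)(C)C(C)(C)C)/C=C/c1ccccc1 | intermediate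
24 | (4S,6R,8R,9E)-4,6,8-tris(TBSO)-10-phenyldec-9-en-1-yne | C#CC[C@H](O[Si](C)(C)C(C)(C)C)C[C@@H](O[Si](C)(C)C(C)(C)C)C[C@@H](O[Si](C)(C)C(C)(C)C)/C=C/c1ccccc1 | intermediate
25 | N,N-dimethylformamide | CN(C)C=O | starting material
26 | lithium acetylide of 24 (in situ) | [Li]C#CC[C@H](O[Si](C)(C)C(C)(C)C)C[C@@H](O[Si](C)(C)C(C)(C)C)C[C@@H](O[Si](C)(C)C(C)(C)C)/C=C/c1ccccc1 | intermediate
27 | (5S,7R,9R,10E)-5,7,9-tris(TBSO)-11-phenylundec-10-en-2-ynal | O=CC#CC[C@H](O[Si](C)(C)C(C)(C)C)C[C@@H](O[Si](C)(C)C(C)(C)C)C[C@@H](O[Si](C)(C)C(C)(C)C)/C=C/c1ccccc1 | intermediate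
28 | B-allylbis(isopinocampheyl)borane derived from (−)-α-pinene | C=CCB([C@H]1C[C@H]2C[C@@H]([C@@H]1C)C2(C)C)[C@H]1C[C@H]2C[C@@H]([C@@H]1C)C2(C)C | starting material
29 | diisopinocampheylborinate of 30 (in situ) | C=CC[C@@H](OB([C@H]1C[C@H]2C[C@@H]([C@@H]1C)C2(C)C)[C@H]1C[C@H]2C[C@@H]([C@@H]1C)C2(C)C)C#CC[C@H](O[Si](C)(C)C(C)(C)C)C[C@@H](O[Si](C)(C)C(C)(C)C)C[C@@H](O[Si](C)(C)C(C)(C)C)/C=C/c1ccccc1 | intermediate
30 | (4R,8S,10R,12R,13E)-8,10,12-tris(TBSO)-14-phenyltetradeca-1,13-dien-5-yn-4-ol | C=CC[C@@H](O)C#CC[C@H](O[Si](C)(C)C(C)(C)C)C[C@@H](O[Si](C)(C)C(C)(C)C)C[C@@H](O[Si](C)(C)C(C)(C)C)/C=C/c1ccccc1 | intermediate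
31 | acryloyl chloride | C=CC(=O)Cl | starting material
32 | (4R,8S,10R,12R,13E)-8,10,12-tris(TBSO)-14-phenyltetradeca-1,13-dien-5-yn-4-yl prop-2-enoate | C=CC[C@@H](OC(=O)C=C)C#CC[C@H](O[Si](C)(C)C(C)(C)C)C[C@@H](O[Si](C)(C)C(C)(C)C)C[C@@H](O[Si](C)(C)C(C)(C)C)/C=C/c1ccccc1 | intermediate
33 | (6R)-6-[(4S,6R,8R,9E)-4,6,8-tris(TBSO)-10-phenyldec-9-en-1-yn-1-yl]-5,6-dihydro-2H-pyran-2-one | O=C1C=CC[C@H](C#CC[C@H](O[Si](C)(C)C(C)(C)C)C[C@@H](O[Si](C)(C)C(C)(C)C)C[C@@H](O[Si](C)(C)C(C)(C)C)/C=C/c2ccccc2)O1 | intermediate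
34 | (6R)-6-[(1Z,4S,6R,8R,9E)-4,6,8-tris(TBSO)-10-phenyldeca-1,9-dien-1-yl]-5,6-dihydro-2H-pyran-2-one | O=C1C=CC[C@H](/C=C\C[C@H](O[Si](C)(C)C(C)(C)C)C[C@@H](O[Si](C)(C)C(C)(C)C)C[C@@H](O[Si](C)(C)C(C)(C)C)/C=C/c2ccccc2)O1 | intermediate
35 | (6R)-6-[(1Z,4S,6R,8R,9E)-4,6,8-trihydroxy-10-phenyldeca-1,9-dien-1-yl]-5,6-dihydro-2H-pyran-2-one | O=C1C=CC[C@H](/C=C\C[C@H](O)C[C@@H](O)C[C@@H](O)/C=C/c2ccccc2)O1 | target

## Totals and risks

Total step count: 18. Longest linear sequence: 18 steps (from 1 and 2 to 35). Compounds 11, 14, 15, 25, 28 and 31 are bought.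

**Step 7 (dehydration beside an oxirane).**
- What may go wrong: the activated benzylic centre may ionise and be captured by the oxirane oxygen. The free hydroxyl of 12 may also add to the oxirane (6-exo closure to an oxane) before it is activated. E selectivity may be incomplete.
- Fallback: the oxirane is postponed, so that the benzylic hydroxyl is the only reactive site when it is eliminated. The detour sets out from 6 and comes back at 13.
- Lactone 6 is opened with MeOH, 2,2-dimethoxypropane and catalytic p-TsOH to methyl 2-[(4R,6S)-6-(chloromethyl)-2,2-dimethyl-1,3-dioxan-4-yl]acetate F1. Reduction with i-Bu2AlH at −78 °C gives 2-[(4R,6S)-6-(chloromethyl)-2,2-dimethyl-1,3-dioxan-4-yl]acetaldehyde F2, and PhMgBr gives 2-[(4S,6S)-6-(chloromethyl)-2,2-dimethyl-1,3-dioxan-4-yl]-1-phenylethan-1-ol F3.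
- Mesylation (MsCl, Et3N) and E2 elimination with DBU in warm toluene give (4S,6R)-4-(chloromethyl)-2,2-dimethyl-6-[(E)-2-phenylethenyl]-1,3-dioxane F4.
- Aqueous AcOH frees (2S,4R,5E)-1-chloro-6-phenylhex-5-ene-2,4-diol F5, and K2CO3 in MeOH closes (1E,3R)-4-[(2S)-oxiran-2-yl]-1-phenylbut-1-en-3-ol F6. TBSCl with imidazole then gives 13.

**Step 9 (unmasking of the C4' ketone).**
- What may go wrong: the liberated β,γ-alkynyl ketone may undergo a prototropic shift to the allenyl ketone, water may be lost across C5'–C6', or the hindered dithiane may hydrolyse slowly.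
- Fallback: C4' never becomes a ketone. The dithiane serves as a formyl anion, and C4' is set by catalyst-controlled propargylation, which also bypasses the relay coupling of step 8. The detour sets out from 13 and comes back at 24.
- 2-Lithio-1,3-dithiane (1,3-dithiane, n-BuLi, THF, made before 13 is added) opens the oxirane at C5' to (2S,4R,5E)-4-(TBSO)-1-(1,3-dithian-2-yl)-6-phenylhex-5-en-2-ol F7. TBSOTf with 2,6-lutidine gives 2-[(2S,4R,5E)-2,4-bis(TBSO)-6-phenylhex-5-en-1-yl]-1,3-dithiane F8, and MeI with CaCO3 in aqueous MeCN gives (3S,5R,6E)-3,5-bis(TBSO)-7-phenylhept-6-enal F9.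
- Keck-type propargylation follows, with allenyltributylstannane, Ti(OiPr)4 and (S)-BINOL. This antipode is expected to direct attack to the Si face, in line with the intrinsic 1,3-anti bias of a β-silyloxy aldehyde. It gives (4S,6R,8R,9E)-6,8-bis(TBSO)-10-phenyldec-9-en-1-yn-4-ol F10, and silylation with TBSOTf gives 24.

**Step 17 (semihydrogenation in the presence of two other alkenes).**
- What may go wrong: hydrogen uptake may run on into the enoate or the styrene, or the new alkene may isomerise from Z to E on the metal. Upstream, in step 16, the alkyne may also interfere with the ruthenium carbene.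
- Fallback: the Z alkene is made before the lactone and without hydrogen gas. The detour sets out from 30 and comes back at 34.
- Propargylic alcohol 30 is reduced with zinc dust activated with Cu(OAc)2 and AgNO3 in MeOH–THF–H2O. This dissolving-metal reduction acts only on the hydroxyl-activated alkyne and leaves all alkenes alone. It gives (4R,5Z,8S,10R,12R,13E)-8,10,12-tris(TBSO)-14-phenyltetradeca-1,5,13-trien-4-ol F11.
- Acryloylation as in step 15 gives (4R,5Z,8S,10R,12R,13E)-8,10,12-tris(TBSO)-14-phenyltetradeca-1,5,13-trien-4-yl prop-2-enoate F12. Ring-closing metathesis as in step 16, now free of any alkyne, closes the six-membered lactone to 34.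

## Further compounds

F1 | step 7 | methyl 2-[(4R,6S)-6-(chloromethyl)-2,2-dimethyl-1,3-dioxan-4-yl]acetate | COC(=O)C[C@H]1C[C@@H](CCl)OC(C)(C)O1
F2 | step 7 | 2-[(4R,6S)-6-(chloromethyl)-2,2-dimethyl-1,3-dioxan-4-yl]acetaldehyde | O=CC[C@H]1C[C@@H](CCl)OC(C)(C)O1
F3 | step 7 | 2-[(4S,6S)-6-(chloromethyl)-2,2-dimethyl-1,3-dioxan-4-yl]-1-phenylethan-1-ol | OC(C[C@H]1C[C@@H](CCl)OC(C)(C)O1)c1ccccc1
F4 | step 7 | (4S,6R)-4-(chloromethyl)-2,2-dimethyl-6-[(E)-2-phenylethenyl]-1,3-dioxane | c1ccccc1/C=C/[C@H]2C[C@@H](CCl)OC(C)(C)O2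
F5 | step 7 | (2S,4R,5E)-1-chloro-6-phenylhex-5-ene-2,4-diol | c1ccccc1/C=C/[C@H](O)C[C@H](O)CCl
F6 | step 7 | (1E,3R)-4-[(2S)-oxiran-2-yl]-1-phenylbut-1-en-3-ol | c1ccccc1/C=C/[C@H](O)C[C@H]2CO2
F7 | step 9 | (2S,4R,5E)-4-(TBSO)-1-(1,3-dithian-2-yl)-6-phenylhex-5-en-2-ol | C1CSC(SC1)C[C@@H](O)C[C@@H](O[Si](C)(C)C(C)(C)C)/C=C/c1ccccc1
F8 | step 9 | 2-[(2S,4R,5E)-2,4-bis(TBSO)-6-phenylhex-5-en-1-yl]-1,3-dithiane | C1CSC(SC1)C[C@@H](O[Si](C)(C)C(C)(C)C)C[C@@H](O[Si](C)(C)C(C)(C)C)/C=C/c1ccccc1
F9 | step 9 | (3S,5R,6E)-3,5-bis(TBSO)-7-phenylhept-6-enal | O=CC[C@@H](O[Si](C)(C)C(C)(C)C)C[C@@H](O[Si](C)(C)C(C)(C)C)/C=C/c1ccccc1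
F10 | step 9 | (4S,6R,8R,9E)-6,8-bis(TBSO)-10-phenyldec-9-en-1-yn-4-ol | C#CC[C@H](O)C[C@@H](O[Si](C)(C)C(C)(C)C)C[C@@H](O[Si](C)(C)C(C)(C)C)/C=C/c1ccccc1
F11 | step 17 | (4R,5Z,8S,10R,12R,13E)-8,10,12-tris(TBSO)-14-phenyltetradeca-1,5,13-trien-4-ol | C=CC[C@@H](O)/C=C\C[C@H](O[Si](C)(C)C(C)(C)C)C[C@@H](O[Si](C)(C)C(C)(C)C)C[C@@H](O[Si](C)(C)C(C)(C)C)/C=C/c1ccccc1
F12 | step 17 | (4R,5Z,8S,10R,12R,13E)-8,10,12-tris(TBSO)-14-phenyltetradeca-1,5,13-trien-4-yl prop-2-enoate | C=CC[C@@H](OC(=O)C=C)/C=C\C[C@H](O[Si](C)(C)C(C)(C)C)C[C@@H](O[Si](C)(C)C(C)(C)C)C[C@@H](O[Si](C)(C)C(C)(C)C)/C=C/c1ccccc1
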